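**Plan**

Numbering: C1, C2 and C5 are the cyclohexane carbons that carry the triketone ring, the OH/CH3 pair and the isopropenyl group; C1'–C6' are the triketone ring carbons (C1' on the cyclohexane, C3' gem-diprenyl, C5' isobutyryl).

- Retrosynthesis cuts C1'–C2' and C4'–C5'. C2'–C3'–C4' is a 2,2-diprenylmalonyl unit and C1'/C6'/C5'/isobutyryl is a β-diketone, so the fragments are dimethyl 2,2-diprenylmalonate and a terpenyl hydroxy β-diketone.
- The β-diketone is cut at C5'–C6' into a cis-fused γ-lactone and the methyl-side enolate of 3-methyl-2-butanone. The lactone goes back through iodolactonisation and a Claisen rearrangement to cis-carveol and (R)-carvone.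
- Forward: the carvone ring is kept, the acetic acid arm is attached by Johnson–Claisen rearrangement, the lactone is closed and then opened to the diketone chain, the malonate is diprenylated separately, and the triketone ring is closed last from the two fragments.
- Stereochemistry: C5 comes from (R)-carvone; C1 from Luche reduction to cis-carveol followed by suprafacial [3,3] transfer; C2 from the cis-fused iodolactonisation. The key step creates no stereocentre.

Key step: step 8

Assumption: the hydroxy β-diketone and the target are written as single keto–enol tautomers; the hydroxy β-diketone may sit partly as its cyclic hemiketal, which gives the same trianion with excess base.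

**Route**

Step 1
Reactants: 1 (R)-(−)-carvone
Product: 2 (1R,5R)-cis-carveol [(1R,5R)-2-methyl-5-(prop-1-en-2-yl)cyclohex-2-en-1-ol]
Conditions: NaBH4, CeCl3·7H2O, MeOH, 0 °C
Reagents that add atoms: none
Why: Luche 1,2-reduction; hydride enters axially on the face opposite the isopropenyl group, so the new carbinol centre should be (1R) with OH cis to the isopropenyl group.

Step 2
Reactants: 2 (1R,5R)-cis-carveol; 3 triethyl orthoacetate
Product: 6 ethyl 2-[(1R,5S)-2-methyl-5-(prop-1-en-2-yl)cyclohex-2-en-1-yl]acetate, via mixed orthoester 4 (not isolated), via ketene acetal 5 (not isolated)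
Conditions: MeC(OEt)3 (excess), EtCO2H (cat.), 140–180 °C (sealed tube)
Reagents that add atoms: triethyl orthoacetate (3), CC(OCC)(OCC)OCC
Why: Johnson–Claisen rearrangement; the suprafacial [3,3] shift of ketene acetal 5 forms the new C–C bond on the face that carried the C–O bond, so the (1R) centre of 6 is set cis to the isopropenyl group by 1,3-chirality transfer.

Step 3
Reactants: 6 ethyl 2-[(1R,5S)-2-methyl-5-(prop-1-en-2-yl)cyclohex-2-en-1-yl]acetate
Product: 7 2-[(1R,5S)-2-methyl-5-(prop-1-en-2-yl)cyclohex-2-en-1-yl]acetic acid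
Conditions: LiOH·H2O, THF/MeOH/H2O, rt; then 1 M HCl
Reagents that add atoms: lithium hydroxide, [Li+].[OH-]
Why: Ordinary ester saponification, which touches neither alkene nor either stereocentre.

Step 4
Reactants: 7 2-[(1R,5S)-2-methyl-5-(prop-1-en-2-yl)cyclohex-2-en-1-yl]acetic acid
Product: 8 (3aR,5R,7S,7aS)-7-iodo-7a-methyl-5-(prop-1-en-2-yl)hexahydro-1-benzofuran-2(3H)-one
Conditions: I2, NaHCO3, MeCN, 0 °C, dark
Reagents that add atoms: iodine, II
Why: Kinetic iodolactonisation; the carboxylate attacks the tertiary alkene carbon 5-exo and anti to the iodonium, and the short tether reaches only its own face, so the ring fusion is cis and the new C–O centre is set cis to the acetic acid arm (iodine trans-diaxial), while the isopropenyl group has no internal nucleophile.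

Step 5
Reactants: 8 (3aR,5R,7S,7aS)-7-iodo-7a-methyl-5-(prop-1-en-2-yl)hexahydro-1-benzofuran-2(3H)-one
Product: 9 (3aR,5S,7aR)-7a-methyl-5-(prop-1-en-2-yl)hexahydro-1-benzofuran-2(3H)-one
Conditions: Bu3SnH, AIBN (cat.), toluene, 80 °C
Reagents that add atoms: none
Why: Radical chain dehalogenation of a secondary iodide; hydrogen transfer from Bu3SnH should outrun 5-endo addition to the isopropenyl group or loss of the β-acyloxy group, and the carbon involved becomes a CH2.

Step 6
Reactants: 9 (3aR,5S,7aR)-7a-methyl-5-(prop-1-en-2-yl)hexahydro-1-benzofuran-2(3H)-one; 10 3-methyl-2-butanone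
Product: 12 1-[(1R,2R,5S)-2-hydroxy-2-methyl-5-(prop-1-en-2-yl)cyclohexyl]-5-methylhexane-2,4-dione, via lithium enolate 11 (not isolated)
Conditions: 10 (3 equiv), LDA (3 equiv), THF, −78 °C; then 9, −78 → 0 °C; AcOH quench at −78 °C
Reagents that add atoms: 3-methyl-2-butanone (10), CC(C)C(C)=O
Why: Crossed Claisen acylation of the kinetic methyl-side lithium enolate by the γ-lactone; the tetrahedral adduct releases the tertiary alkoxide, and a second equivalent of enolate turns the β-diketone into its diketonate, which holds the chain open.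

Step 7
Reactants: 13 dimethyl malonate; 14 prenyl bromide
Product: 16 dimethyl 2,2-bis(3-methylbut-2-en-1-yl)malonate, via monoprenyl malonate 15 (not isolated)
Conditions: NaH (2.3 equiv), 14 (2.3 equiv), THF, 0 → 50 °C
Reagents that add atoms: prenyl bromide (14), CC(C)=CCBr
Why: Double SN2 C-alkylation of the malonate anion with a primary allylic bromide, the second deprotonation and alkylation installing the quaternary carbon.

Step 8
Reactants: 12 1-[(1R,2R,5S)-2-hydroxy-2-methyl-5-(prop-1-en-2-yl)cyclohexyl]-5-methylhexane-2,4-dione; 16 dimethyl 2,2-bis(3-methylbut-2-en-1-yl)malonate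
Product: 19 3,5-dihydroxy-4-[(1R,2R,5S)-2-hydroxy-2-methyl-5-(prop-1-en-2-yl)cyclohexyl]-2-(2-methylpropanoyl)-6,6-bis(3-methylbut-2-en-1-yl)cyclohexa-2,4-dien-1-one, via trilithium trianion 17 (not isolated), via open-chain triketo ester 18 (not isolated)
Conditions: LDA (4.5 equiv), THF, −78 → 0 °C; then 16 (1.2 equiv), 0 °C → rt; 1 M HCl, 0 °C
Reagents that add atoms: dimethyl 2,2-bis(3-methylbut-2-en-1-yl)malonate (16), COC(=O)C(CC=C(C)C)(CC=C(C)C)C(=O)OC
Why: LDA removes the OH proton, a central diketone proton and then a proton of the methylene next to the cyclohexane; the terminal carbanion of trianion 17 adds to one ester of 16 and expels methoxide (C1'–C2'), giving triketo ester 18 as its polyenolate. The doubly activated C5' of 18 then attacks the second ester in a Dieckmann condensation (C4'–C5'), a 6-exo-trig closure of an enolate carbon onto an ester carbonyl that forms the carbocyclic triketone ring and is pulled forward by the triacylmethane-type enolate of 19. The closest known reaction types are the terminal C-acylation of β-diketone 1,3-dianions by esters and the condensation of ketone enolates with 2,2-dialkylmalonic esters to 4,4-dialkylcyclohexane-1,3,5-triones. No stereocentre is created; the three cyclohexane centres are spectators and the tertiary alcohol rides through as its lithium alkoxide. The step needs the second C-deprotonation at the methylene and not at the isopropyl methine, which the usual methyl > methylene > methine order of dianion formation and the neighbouring lithium alkoxide should secure; it also needs C- over O-acylation in the closure, which is secured because an O-acylated enol lactone can revert under the lithium methoxide present while the trione enolate is the thermodynamic sink. Malonate 16 has no α-proton, so it can neither quench the trianion nor self-condense.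

**Compound list**

1 | (R)-(−)-carvone | C=C(C)[C@H]1CC(=O)C(C)=CC1 | starting material
2 | (1R,5R)-cis-carveol, (1R,5R)-2-methyl-5-(prop-1-en-2-yl)cyclohex-2-en-1-ol | C=C(C)[C@H]1C[C@@H](O)C(C)=CC1 | intermediate
3 | triethyl orthoacetate | CC(OCC)(OCC)OCC | starting material
4 | mixed orthoester, (1R,5R)-1-(1,1-diethoxyethoxy)-2-methyl-5-(prop-1-en-2-yl)cyclohex-2-ene | C=C(C)[C@H]1C[C@@H](OC(C)(OCC)OCC)C(C)=CC1 | intermediate
5 | ketene acetal, (1R,5R)-1-(1-ethoxyethenoxy)-2-methyl-5-(prop-1-en-2-yl)cyclohex-2-ene | C=C(C)[C@H]1C[C@@H](OC(=C)OCC)C(C)=CC1 | intermediate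
6 | ethyl 2-[(1R,5S)-2-methyl-5-(prop-1-en-2-yl)cyclohex-2-en-1-yl]acetate | C=C(C)[C@H]1CC=C(C)[C@@H](CC(=O)OCC)C1 | intermediate
7 | 2-[(1R,5S)-2-methyl-5-(prop-1-en-2-yl)cyclohex-2-en-1-yl]acetic acid | C=C(C)[C@H]1CC=C(C)[C@@H](CC(=O)O)C1 | intermediate
8 | (3aR,5R,7S,7aS)-7-iodo-7a-methyl-5-(prop-1-en-2-yl)hexahydro-1-benzofuran-2(3H)-one | C=C(C)[C@H]1C[C@H](I)[C@@]2(C)OC(=O)C[C@H]2C1 | intermediate
9 | (3aR,5S,7aR)-7a-methyl-5-(prop-1-en-2-yl)hexahydro-1-benzofuran-2(3H)-one | C=C(C)[C@H]1CC[C@@]2(C)OC(=O)C[C@H]2C1 | intermediate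
10 | 3-methyl-2-butanone | CC(C)C(C)=O | starting material
11 | lithium 3-methylbut-1-en-2-olate | [Li+].C=C([O-])C(C)C | intermediate
12 | 1-[(1R,2R,5S)-2-hydroxy-2-methyl-5-(prop-1-en-2-yl)cyclohexyl]-5-methylhexane-2,4-dione | C=C(C)[C@H]1CC[C@@](C)(O)[C@@H](CC(=O)CC(=O)C(C)C)C1 | intermediate
13 | dimethyl malonate | COC(=O)CC(=O)OC | starting material
14 | prenyl bromide, 1-bromo-3-methylbut-2-ene | CC(C)=CCBr | starting material
15 | dimethyl 2-(3-methylbut-2-en-1-yl)malonate | COC(=O)C(CC=C(C)C)C(=O)OC | intermediate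
16 | dimethyl 2,2-bis(3-methylbut-2-en-1-yl)malonate | COC(=O)C(CC=C(C)C)(CC=C(C)C)C(=O)OC | intermediate
17 | trilithium trianion of 12 (alkoxide plus dienediolate) | [Li+].[Li+].[Li+].C=C(C)[C@H]1CC[C@@](C)([O-])[C@@H](C=C([O-])C=C([O-])C(C)C)C1 | intermediate
18 | methyl 4-[(1R,2R,5S)-2-hydroxy-2-methyl-5-(prop-1-en-2-yl)cyclohexyl]-8-methyl-2,2-bis(3-methylbut-2-en-1-yl)-3,5,7-trioxononanoate (present in the flask as its lithium polyenolate; C4 of the chain is enolised and has no fixed configuration) | C=C(C)[C@H]1CC[C@@](C)(O)[C@@H](C(C(=O)CC(=O)C(C)C)C(=O)C(CC=C(C)C)(CC=C(C)C)C(=O)OC)C1 | intermediate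
19 | 3,5-dihydroxy-4-[(1R,2R,5S)-2-hydroxy-2-methyl-5-(prop-1-en-2-yl)cyclohexyl]-2-(2-methylpropanoyl)-6,6-bis(3-methylbut-2-en-1-yl)cyclohexa-2,4-dien-1-one | C=C(C)[C@H]1CC[C@@](C)(O)[C@@H](C2=C(O)C(CC=C(C)C)(CC=C(C)C)C(=O)C(C(=O)C(C)C)=C2O)C1 | target

**Step count**

Total: 8 steps. Longest linear sequence: 7 steps (steps 1–6 and 8, from (R)-carvone); step 7 is a one-step side branch.

**Steps most likely to fail**

Step 8. The hindered secondary carbanion may add too slowly to the neopentyl-type methyl ester, so that proton transfer, incomplete trianion formation or O-cyclisation to an enol lactone takes over. The fallback forms the two C–C bonds in separate operations with an activated malonyl half-ester. It sets out from 16 and 12 and returns at 19. Mono-saponification of 16 (KOH, 1 equiv, MeOH/H2O) should give 2-(methoxycarbonyl)-5-methyl-2-(3-methylbut-2-en-1-yl)hex-4-enoic acid F1. Carbonyldiimidazole in THF converts this into methyl 2-(1H-imidazole-1-carbonyl)-5-methyl-2-(3-methylbut-2-en-1-yl)hex-4-enoate F2. Trianion 17, made from 12 as before, is C-acylated by this far more electrophilic acyl donor at −78 °C, and the open-chain triketo ester 18 is now isolated after a mild acidic quench. A separate Dieckmann condensation under equilibrating conditions (NaOMe, MeOH, rt to reflux) then closes 18 to 19.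

Step 6. The lactone adduct may stop at the cyclic lactol stage, the lactone may be enolised instead of acylated, or the product may cyclise and dehydrate to a furanoid enol ether on work-up. The fallback opens the lactone first and acylates the enolate with a protected Weinreb amide. It sets out from 9 and returns at 12. Aminolysis of 9 (MeONHMe·HCl, Me3Al, CH2Cl2) should give 2-[(1R,2R,5S)-2-hydroxy-2-methyl-5-(prop-1-en-2-yl)cyclohexyl]-N-methoxy-N-methylacetamide F3. Silylation (TESOTf, 2,6-lutidine) gives N-methoxy-N-methyl-2-[(1R,2R,5S)-2-methyl-5-(prop-1-en-2-yl)-2-(triethylsilyloxy)cyclohexyl]acetamide F4. Lithium enolate 11 (excess, THF, −78 → 0 °C) acylates cleanly on the Weinreb amide to give 5-methyl-1-[(1R,2R,5S)-2-methyl-5-(prop-1-en-2-yl)-2-(triethylsilyloxy)cyclohexyl]hexane-2,4-dione F5. Buffered fluoride (TBAF, AcOH, THF) removes the silyl group to give 12.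

Step 2. The rearrangement needs the pseudoequatorial C–O bond of cis-carveol to turn pseudoaxial, and at 140–180 °C with acid the mixed orthoester may instead eliminate to menthatrienes. The fallback is an Ireland–Claisen rearrangement under basic conditions below 60 °C. It sets out from 2 and returns at 7, which makes step 3 unnecessary. Acetylation of 2 (Ac2O, pyridine, DMAP) gives (1R,5R)-2-methyl-5-(prop-1-en-2-yl)cyclohex-2-en-1-yl acetate F6. LDA and TMSCl in THF at −78 °C convert it into the silyl ketene acetal trimethyl({1-[(1R,5R)-2-methyl-5-(prop-1-en-2-yl)cyclohex-2-en-1-yl]oxyethenyl}oxy)silane F7. Warming to rt–60 °C should bring about the same suprafacial [3,3] shift to trimethylsilyl 2-[(1R,5S)-2-methyl-5-(prop-1-en-2-yl)cyclohex-2-en-1-yl]acetate F8, which aqueous work-up hydrolyses to acid 7.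

**Further compounds**

F1 | step 8 | 2-(methoxycarbonyl)-5-methyl-2-(3-methylbut-2-en-1-yl)hex-4-enoic acid | COC(=O)C(CC=C(C)C)(CC=C(C)C)C(=O)O
F2 | step 8 | methyl 2-(1H-imidazole-1-carbonyl)-5-methyl-2-(3-methylbut-2-en-1-yl)hex-4-enoate | COC(=O)C(CC=C(C)C)(CC=C(C)C)C(=O)n1ccnc1
F3 | step 6 | 2-[(1R,2R,5S)-2-hydroxy-2-methyl-5-(prop-1-en-2-yl)cyclohexyl]-N-methoxy-N-methylacetamide | C=C(C)[C@H]1CC[C@@](C)(O)[C@@H](CC(=O)N(C)OC)C1
F4 | step 6 | N-methoxy-N-methyl-2-[(1R,2R,5S)-2-methyl-5-(prop-1-en-2-yl)-2-(triethylsilyloxy)cyclohexyl]acetamide | C=C(C)[C@H]1CC[C@@](C)(O[Si](CC)(CC)CC)[C@@H](CC(=O)N(C)OC)C1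
F5 | step 6 | 5-methyl-1-[(1R,2R,5S)-2-methyl-5-(prop-1-en-2-yl)-2-(triethylsilyloxy)cyclohexyl]hexane-2,4-dione | C=C(C)[C@H]1CC[C@@](C)(O[Si](CC)(CC)CC)[C@@H](CC(=O)CC(=O)C(C)C)C1
F6 | step 2 | (1R,5R)-2-methyl-5-(prop-1-en-2-yl)cyclohex-2-en-1-yl acetate | C=C(C)[C@H]1C[C@@H](OC(C)=O)C(C)=CC1
F7 | step 2 | trimethyl({1-[(1R,5R)-2-methyl-5-(prop-1-en-2-yl)cyclohex-2-en-1-yl]oxyethenyl}oxy)silane | C=C(C)[C@H]1C[C@@H](OC(=C)O[Si](C)(C)C)C(C)=CC1
F8 | step 2 | trimethylsilyl 2-[(1R,5S)-2-methyl-5-(prop-1-en-2-yl)cyclohex-2-en-1-yl]acetate | C=C(C)[C@H]1CC=C(C)[C@@H](CC(=O)O[Si](C)(C)C)C1
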